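**Retrosynthetic overview**
1. Target ⇐ C6 acetoxylation of the ketone enolate ⇐ epoxy ketone 17 ⇐ oxidation of bis-epoxy alcohol 16.
2. 16 ⇐ both oxiranes made in one flask from allylic alcohol 14: ring C3–C4 oxirane by C5-hydroxyl-directed vanadium epoxidation, then side-chain C10–C11 oxirane by Shi epoxidation.
3. 14 ⇐ Luche reduction ⇐ 13 ⇐ side chain grown from the isopropenyl group: allylic oxidation to the C8 aldehyde, Brown allylation (8S), cross-metathesis, tigloylation.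
4. C2 oxygen ⇐ thermodynamic siloxydiene of (R)-carvone plus singlet oxygen, then Mitsunobu inversion with tiglic acid.
5. Ring order: the cyclohexane ring comes intact from (R)-carvone; the ring oxirane and the side-chain oxirane are formed together in step 9.

Assumption and locants: the SMILES is read as the (1R,2S,3S,4S,6S,8S,10R) isomer with two (E)-2-methylbut-2-enoates (tiglates); locants used below are ring C1 (side chain), C2 (O-tiglate), C3–C4 (epoxide, methyl on C4), C5 (C=O), C6 (OAc), side chain C7(=C14H2)–C8(O-tiglate)–C9–C10–C11(Me)2 (epoxide); α is the ring face of the C1 side chain, β the opposite face.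

**Step 1**
Reactants: 1 (R)-(−)-carvone
Product: 3 trimethyl{[(5S)-2-methyl-5-(prop-1-en-2-yl)cyclohexa-1,3-dien-1-yl]oxy}silane, via potassium dienolate 2 (not isolated)
Conditions: t-BuOK, THF, 0 °C, 1 h; then Me3SiCl, −78 → 0 °C
Reagents that add atoms: chlorotrimethylsilane C[Si](C)(C)Cl
Why: Equilibrating deprotonation removes the γ-hydrogen at C2 to give the through-conjugated dienolate, which is O-silylated (thermodynamic silyl dienol ether formation); the C1 stereocentre of carvone is untouched.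

**Step 2**
Reactants: 3 trimethyl{[(5S)-2-methyl-5-(prop-1-en-2-yl)cyclohexa-1,3-dien-1-yl]oxy}silane
Product: 6 (4S,5R)-4-hydroxy-2-methyl-5-(prop-1-en-2-yl)cyclohex-2-en-1-one, via endoperoxide 4 (not isolated), via hydroperoxide 5 (not isolated)
Conditions: O2, hν, tetraphenylporphyrin (cat.), CH2Cl2, −78 °C; then MeOH, PPh3, −78 °C → rt
Reagents that add atoms: dioxygen O=O
Why: Singlet-oxygen [4+2] cycloaddition across C2/C5 of the siloxydiene occurs mainly on the β face (anti to the C1 isopropenyl group), methanolysis of the silyl peroxy-ketal releases the enone and the C2 hydroperoxide (Kornblum–DeLaMare-type collapse) and PPh3 reduces the O–O bond, so C2 is set as 2β-OH (the minor 2α epimer is removed by chromatography).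

**Step 3**
Reactants: 6 (4S,5R)-4-hydroxy-2-methyl-5-(prop-1-en-2-yl)cyclohex-2-en-1-one
Product: 7 (1R,6R)-3-methyl-4-oxo-6-(prop-1-en-2-yl)cyclohex-2-en-1-yl (2E)-2-methylbut-2-enoate
Conditions: tiglic acid, PPh3, DIAD, toluene, 0 °C → rt
Reagents that add atoms: tiglic acid C/C=C(\C)C(=O)O
Why: Mitsunobu esterification displaces the oxyphosphonium ion by SN2, inverting C2 to the 2α tiglate (cis to the side chain) required in the target.

**Step 4**
Reactants: 7 (1R,6R)-3-methyl-4-oxo-6-(prop-1-en-2-yl)cyclohex-2-en-1-yl (2E)-2-methylbut-2-enoate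
Product: 9 (1R,6R)-3-methyl-4-oxo-6-(3-oxoprop-1-en-2-yl)cyclohex-2-en-1-yl (2E)-2-methylbut-2-enoate, via allylic alcohol 8 (not isolated)
Conditions: SeO2 (0.3 equiv), t-BuOOH, salicylic acid (cat.), CH2Cl2, rt; then MnO2, rt
Reagents that add atoms: selenium dioxide O=[Se]=O (oxygen carrier); tert-butyl hydroperoxide CC(C)(C)OO (terminal oxygen source)
Why: Riley allylic oxidation (SeO2 ene reaction then [2,3] shift) attacks only the electron-rich isopropenyl group at its methyl (the enone and tiglate olefins are deactivated), and MnO2 takes the primary allylic alcohol to the 2-substituted acrolein; no stereocentre is involved.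

**Step 5**
Reactants: 9 (1R,6R)-3-methyl-4-oxo-6-(3-oxoprop-1-en-2-yl)cyclohex-2-en-1-yl (2E)-2-methylbut-2-enoate
Product: 11 (1R,6R)-6-[(3S)-3-hydroxyhexa-1,5-dien-2-yl]-3-methyl-4-oxocyclohex-2-en-1-yl (2E)-2-methylbut-2-enoate, via borinate ester 10 (not isolated)
Conditions: (−)-Ipc2B(allyl), Et2O, −78 °C; then HOCH2CH2NH2, rt
Reagents that add atoms: (−)-B-allyldiisopinocampheylborane C=CCB([C@@H]1C[C@@H]2C[C@H]([C@H]1C)C2(C)C)[C@@H]1C[C@@H]2C[C@H]([C@H]1C)C2(C)C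
Why: Brown asymmetric allylboration through a chair Zimmerman–Traxler transition state adds allyl to the aldehyde (far faster than to the enone carbonyl) under reagent control, giving the 8S carbinol (same facial sense as benzaldehyde → S with the reagent from (+)-α-pinene).

**Step 6**
Reactants: 11 (1R,6R)-6-[(3S)-3-hydroxyhexa-1,5-dien-2-yl]-3-methyl-4-oxocyclohex-2-en-1-yl (2E)-2-methylbut-2-enoate
Product: 12 (1R,6R)-6-[(3S)-3-hydroxy-6-methylhepta-1,5-dien-2-yl]-3-methyl-4-oxocyclohex-2-en-1-yl (2E)-2-methylbut-2-enoate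
Conditions: second-generation Grubbs catalyst (H2IMes)(PCy3)Cl2Ru=CHPh (5 mol%), 2-methylbut-2-ene (excess), CH2Cl2, 40 °C
Reagents that add atoms: 2-methylbut-2-ene CC=C(C)C
Why: Olefin cross-metathesis converts only the monosubstituted vinyl group into the trisubstituted C10=C11 olefin (the 1,1-disubstituted and conjugated olefins are metathesis-inert); C8 is not touched.

**Step 7**
Reactants: 12 (1R,6R)-6-[(3S)-3-hydroxy-6-methylhepta-1,5-dien-2-yl]-3-methyl-4-oxocyclohex-2-en-1-yl (2E)-2-methylbut-2-enoate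
Product: 13 (1R,6R)-3-methyl-6-[(3S)-6-methyl-3-{[(2E)-2-methylbut-2-enoyl]oxy}hepta-1,5-dien-2-yl]-4-oxocyclohex-2-en-1-yl (2E)-2-methylbut-2-enoate
Conditions: tiglic anhydride, DMAP (cat.), pyridine, CH2Cl2, rt
Reagents that add atoms: tiglic anhydride C/C=C(\C)C(=O)OC(=O)/C(C)=C/C
Why: DMAP-catalysed acylation (Steglich-type acyl transfer) of the C8 hydroxyl with retention; this also deactivates the C7=C14 olefin for the later oxidations.

**Step 8**
Reactants: 13 (1R,6R)-3-methyl-6-[(3S)-6-methyl-3-{[(2E)-2-methylbut-2-enoyl]oxy}hepta-1,5-dien-2-yl]-4-oxocyclohex-2-en-1-yl (2E)-2-methylbut-2-enoate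
Product: 14 (1R,4R,6R)-4-hydroxy-3-methyl-6-[(3S)-6-methyl-3-{[(2E)-2-methylbut-2-enoyl]oxy}hepta-1,5-dien-2-yl]cyclohex-2-en-1-yl (2E)-2-methylbut-2-enoate
Conditions: NaBH4, CeCl3·7H2O, MeOH, −78 °C
Reagents that add atoms: none
Why: Luche 1,2-reduction of the enone with hydride delivered to the β face (as in carvone → cis-carveol) gives the 5α allylic alcohol, cis to the C1 side chain, which serves as a temporary directing group; the esters are untouched.

**Step 9**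
Reactants: 14 (1R,4R,6R)-4-hydroxy-3-methyl-6-[(3S)-6-methyl-3-{[(2E)-2-methylbut-2-enoyl]oxy}hepta-1,5-dien-2-yl]cyclohex-2-en-1-yl (2E)-2-methylbut-2-enoate
Product: 16 (8S,10R)-3α,4α:10,11-diepoxy-5α-hydroxy-2α,8-bis(tigloyloxy)bisabol-7(14)-ene, via ring epoxide 15 (not isolated)
Conditions: VO(acac)2 (5 mol%), t-BuOOH, toluene, 0 °C → rt; then in the same flask D-fructose-derived Shi ketone (30 mol%), Oxone (2KHSO5·KHSO4·K2SO4), K2CO3, n-Bu4NHSO4, MeCN–(MeO)2CH2–H2O (pH 10.5), 0 °C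
Reagents that add atoms: tert-butyl hydroperoxide CC(C)(C)OO; potassium peroxymonosulfate [K+].[O-]S(=O)(=O)OO
Why: The vanadate ester of the 5α-hydroxyl delivers oxygen to C3=C4 on the α face (hydroxyl-directed Sharpless–Michaelson epoxidation, setting C3 and C4 against the steric bias), and the chiral dioxirane then epoxidises only the remaining electron-rich trisubstituted C10=C11 olefin under catalyst control (Shi epoxidation, spiro transition state) to set 10R, so both oxirane rings arise in one operation.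

**Step 10**
Reactants: 16 (8S,10R)-3α,4α:10,11-diepoxy-5α-hydroxy-2α,8-bis(tigloyloxy)bisabol-7(14)-ene
Product: 17 (1R,2S,3S,4S,8S,10R)-3,4:10,11-diepoxy-2,8-bis(tigloyloxy)bisabol-7(14)-en-5-one
Conditions: Dess–Martin periodinane, pyridine, CH2Cl2, 0 °C → rt
Reagents that add atoms: none
Why: Dess–Martin oxidation of the secondary alcohol under buffered conditions gives the α,β-epoxy ketone; C4 is quaternary, so no centre can epimerise, and epoxides and esters survive.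

**Step 11**
Reactants: 17 (1R,2S,3S,4S,8S,10R)-3,4:10,11-diepoxy-2,8-bis(tigloyloxy)bisabol-7(14)-en-5-one
Product: 20 CNP0407453.3 [(1R,2S,3S,4S,6S,8S,10R)-6-acetoxy-3,4:10,11-diepoxy-2,8-bis(tigloyloxy)bisabol-7(14)-en-5-one], via sodium enolate 18 (not isolated), via sodium alkoxide 19 (not isolated)
Conditions: NaN(SiMe3)2, THF, −78 °C; 2-(phenylsulfonyl)-3-phenyloxaziridine, −78 °C; then Ac2O, DMAP, −78 → 0 °C
Reagents that add atoms: 2-(phenylsulfonyl)-3-phenyloxaziridine O=S(=O)(N1OC1c1ccccc1)c1ccccc1; acetic anhydride CC(=O)OC(C)=O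
Why: The ketone can enolise only toward C6 (C4 is quaternary), the Davis oxaziridine attacks the enolate on the β face anti to the adjacent C1 side chain (Davis α-hydroxylation) and the alkoxide is acetylated in situ, setting the 6β-acetate trans to the side chain.

**Compound list**
1 | (R)-(−)-carvone, (5R)-2-methyl-5-(prop-1-en-2-yl)cyclohex-2-en-1-one | C=C(C)[C@@H]1CC=C(C)C(=O)C1 | starting material
2 | potassium (5S)-2-methyl-5-(prop-1-en-2-yl)cyclohexa-1,3-dien-1-olate (extended dienolate, not isolated) | C=C(C)[C@@H]1C=CC(C)=C([O-])C1.[K+] | intermediate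
3 | trimethyl{[(5S)-2-methyl-5-(prop-1-en-2-yl)cyclohexa-1,3-dien-1-yl]oxy}silane | C=C(C)[C@@H]1C=CC(C)=C(O[Si](C)(C)C)C1 | intermediate
4 | 6-methyl-8-(prop-1-en-2-yl)-1-(trimethylsilyloxy)-2,3-dioxabicyclo[2.2.2]oct-5-ene, peroxide bridge anti to the isopropenyl group (not isolated) | C=C(C)[C@@H]1[C@H]2OO[C@@](O[Si](C)(C)C)(C1)C(C)=C2 | intermediate
5 | (4S,5R)-4-hydroperoxy-2-methyl-5-(prop-1-en-2-yl)cyclohex-2-en-1-one (not isolated) | C=C(C)[C@@H]1[C@@H](OO)C=C(C)C(=O)C1 | intermediate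
6 | (4S,5R)-4-hydroxy-2-methyl-5-(prop-1-en-2-yl)cyclohex-2-en-1-one (2β-OH, trans to side chain) | C=C(C)[C@@H]1[C@@H](O)C=C(C)C(=O)C1 | intermediate
7 | (1R,6R)-3-methyl-4-oxo-6-(prop-1-en-2-yl)cyclohex-2-en-1-yl (2E)-2-methylbut-2-enoate (2α-tiglate) | C=C(C)[C@@H]1[C@H](OC(=O)/C(C)=C/C)C=C(C)C(=O)C1 | intermediate
8 | (1R,6R)-6-(3-hydroxyprop-1-en-2-yl)-3-methyl-4-oxocyclohex-2-en-1-yl (2E)-2-methylbut-2-enoate (not isolated) | C=C(CO)[C@@H]1[C@H](OC(=O)/C(C)=C/C)C=C(C)C(=O)C1 | intermediate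
9 | (1R,6R)-3-methyl-4-oxo-6-(3-oxoprop-1-en-2-yl)cyclohex-2-en-1-yl (2E)-2-methylbut-2-enoate | C=C(C=O)[C@@H]1[C@H](OC(=O)/C(C)=C/C)C=C(C)C(=O)C1 | intermediate
10 | diisopinocampheylborinate ester of 11 at the C8 oxygen (not isolated) | C=C([C@@H]1[C@H](OC(=O)/C(C)=C/C)C=C(C)C(=O)C1)[C@H](CC=C)OB([C@@H]1C[C@@H]2C[C@H]([C@H]1C)C2(C)C)[C@@H]1C[C@@H]2C[C@H]([C@H]1C)C2(C)C | intermediate
11 | (1R,6R)-6-[(3S)-3-hydroxyhexa-1,5-dien-2-yl]-3-methyl-4-oxocyclohex-2-en-1-yl (2E)-2-methylbut-2-enoate | C=C([C@@H]1[C@H](OC(=O)/C(C)=C/C)C=C(C)C(=O)C1)[C@H](CC=C)O | intermediate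
12 | (1R,6R)-6-[(3S)-3-hydroxy-6-methylhepta-1,5-dien-2-yl]-3-methyl-4-oxocyclohex-2-en-1-yl (2E)-2-methylbut-2-enoate | C=C([C@@H]1[C@H](OC(=O)/C(C)=C/C)C=C(C)C(=O)C1)[C@H](CC=C(C)C)O | intermediate
13 | (1R,6R)-3-methyl-6-[(3S)-6-methyl-3-{[(2E)-2-methylbut-2-enoyl]oxy}hepta-1,5-dien-2-yl]-4-oxocyclohex-2-en-1-yl (2E)-2-methylbut-2-enoate | C=C([C@@H]1[C@H](OC(=O)/C(C)=C/C)C=C(C)C(=O)C1)[C@H](CC=C(C)C)OC(=O)/C(C)=C/C | intermediate
14 | (1R,4R,6R)-4-hydroxy-3-methyl-6-[(3S)-6-methyl-3-{[(2E)-2-methylbut-2-enoyl]oxy}hepta-1,5-dien-2-yl]cyclohex-2-en-1-yl (2E)-2-methylbut-2-enoate (5α-OH) | C=C([C@@H]1[C@H](OC(=O)/C(C)=C/C)C=C(C)[C@H](O)C1)[C@H](CC=C(C)C)OC(=O)/C(C)=C/C | intermediate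
15 | (8S)-3α,4α-epoxy-5α-hydroxy-2α,8-bis(tigloyloxy)bisabola-7(14),10-diene (ring epoxide of 14, not isolated) | C=C([C@@H]1[C@H](OC(=O)/C(C)=C/C)[C@@H]2O[C@]2(C)[C@H](O)C1)[C@H](CC=C(C)C)OC(=O)/C(C)=C/C | intermediate
16 | (8S,10R)-3α,4α:10,11-diepoxy-5α-hydroxy-2α,8-bis(tigloyloxy)bisabol-7(14)-ene | C=C([C@@H]1[C@H](OC(=O)/C(C)=C/C)[C@@H]2O[C@]2(C)[C@H](O)C1)[C@H](C[C@H]1OC1(C)C)OC(=O)/C(C)=C/C | intermediate
17 | (1R,2S,3S,4S,8S,10R)-3,4:10,11-diepoxy-2,8-bis(tigloyloxy)bisabol-7(14)-en-5-one | C=C([C@@H]1[C@H](OC(=O)/C(C)=C/C)[C@@H]2O[C@]2(C)C(=O)C1)[C@H](C[C@H]1OC1(C)C)OC(=O)/C(C)=C/C | intermediate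
18 | sodium C5(O)=C6 enolate of 17 (not isolated) | C=C([C@@H]1[C@H](OC(=O)/C(C)=C/C)[C@@H]2O[C@]2(C)C([O-])=C1)[C@H](C[C@H]1OC1(C)C)OC(=O)/C(C)=C/C.[Na+] | intermediate
19 | sodium 6β-alkoxide of the 6β-hydroxy derivative of 17 (not isolated) | C=C([C@@H]1[C@H](OC(=O)/C(C)=C/C)[C@@H]2O[C@]2(C)C(=O)[C@H]1[O-])[C@H](C[C@H]1OC1(C)C)OC(=O)/C(C)=C/C.[Na+] | intermediate
20 | CNP0407453.3, (1R,2S,3S,4S,6S,8S,10R)-6-acetoxy-3,4:10,11-diepoxy-2,8-bis(tigloyloxy)bisabol-7(14)-en-5-one | C=C([C@@H]1[C@H](OC(=O)/C(C)=C/C)[C@@H]2O[C@]2(C)C(=O)[C@H]1OC(C)=O)[C@H](C[C@H]1OC1(C)C)OC(=O)/C(C)=C/C | target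

**Totals**
Total step count: 11. Longest linear sequence: 11 steps from (R)-carvone.

**Steps most likely to fail, with fallbacks**

Step 2 (face selectivity of the singlet-oxygen addition is expected to be modest, and it rests on the regiochemistry of step 1). The fallback sets out from 3 and returns at 7, fixing C2 by hydride delivery instead. The hydroperoxide 5, generated as in step 2, is dehydrated with Ac2O/Et3N (Kornblum–DeLaMare) to (5R)-2-methyl-5-(prop-1-en-2-yl)cyclohex-2-ene-1,4-dione F1. Both carbonyls are reduced with NaBH4/CeCl3·7H2O from the β face to (1R,4R,5R)-2-methyl-5-(prop-1-en-2-yl)cyclohex-2-ene-1,4-diol F2. MnO2 re-oxidises the less hindered C5 carbinol to (4R,5R)-4-hydroxy-2-methyl-5-(prop-1-en-2-yl)cyclohex-2-en-1-one F3. Acylation with tiglic anhydride/DMAP then gives 7 with retention at C2.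

Step 3 (Mitsunobu reaction of a hindered γ-hydroxy enone with a weak acid; elimination toward a phenol can compete). The fallback sets out from 6 and returns at 7. The alcohol is converted with MsCl/Et3N into (1S,6R)-3-methyl-4-oxo-6-(prop-1-en-2-yl)cyclohex-2-en-1-yl methanesulfonate F4. This is displaced with inversion by cesium tiglate (CsO2C–C(CH3)=CHCH3, 18-crown-6, toluene) to give 7.

Step 9 (vanadium and peroxide carried into the Oxone stage, and possible over-oxidation of C7=C14). The fallback sets out from 13 and returns at 16, with the two epoxidations separated and reordered. Shi epoxidation is run first on enone 13, whose ring olefin is inert to the dioxirane. This gives (1R,6R)-6-[(3S)-4-[(2R)-3,3-dimethyloxiran-2-yl]-3-{[(2E)-2-methylbut-2-enoyl]oxy}but-1-en-2-yl]-3-methyl-4-oxocyclohex-2-en-1-yl (2E)-2-methylbut-2-enoate F5. Luche reduction then gives the 5α-alcohol (1R,4R,6R)-6-[(3S)-4-[(2R)-3,3-dimethyloxiran-2-yl]-3-{[(2E)-2-methylbut-2-enoyl]oxy}but-1-en-2-yl]-4-hydroxy-3-methylcyclohex-2-en-1-yl (2E)-2-methylbut-2-enoate F6. VO(acac)2/t-BuOOH epoxidation of F6, directed by the hydroxyl, gives 16.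

**Further compounds**
F1 | step 2 | (5R)-2-methyl-5-(prop-1-en-2-yl)cyclohex-2-ene-1,4-dione | C=C(C)[C@@H]1C(=O)C=C(C)C(=O)C1
F2 | step 2 | (1R,4R,5R)-2-methyl-5-(prop-1-en-2-yl)cyclohex-2-ene-1,4-diol | C=C(C)[C@@H]1[C@H](O)C=C(C)[C@H](O)C1
F3 | step 2 | (4R,5R)-4-hydroxy-2-methyl-5-(prop-1-en-2-yl)cyclohex-2-en-1-one | C=C(C)[C@@H]1[C@H](O)C=C(C)C(=O)C1
F4 | step 3 | (1S,6R)-3-methyl-4-oxo-6-(prop-1-en-2-yl)cyclohex-2-en-1-yl methanesulfonate | C=C(C)[C@@H]1[C@@H](OS(C)(=O)=O)C=C(C)C(=O)C1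
F5 | step 9 | (1R,6R)-6-[(3S)-4-[(2R)-3,3-dimethyloxiran-2-yl]-3-{[(2E)-2-methylbut-2-enoyl]oxy}but-1-en-2-yl]-3-methyl-4-oxocyclohex-2-en-1-yl (2E)-2-methylbut-2-enoate | C=C([C@@H]1[C@H](OC(=O)/C(C)=C/C)C=C(C)C(=O)C1)[C@H](C[C@H]1OC1(C)C)OC(=O)/C(C)=C/C
F6 | step 9 | (1R,4R,6R)-6-[(3S)-4-[(2R)-3,3-dimethyloxiran-2-yl]-3-{[(2E)-2-methylbut-2-enoyl]oxy}but-1-en-2-yl]-4-hydroxy-3-methylcyclohex-2-en-1-yl (2E)-2-methylbut-2-enoate | C=C([C@@H]1[C@H](OC(=O)/C(C)=C/C)C=C(C)[C@H](O)C1)[C@H](C[C@H]1OC1(C)C)OC(=O)/C(C)=C/C
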